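**Plan**

- Retrosynthesis: the ester between the halves is cut at its O–CH2 bond (carboxylate + spiro-epoxide). In the left half the oxepinone is cut at its C=C (ring-closing metathesis) and at the lactone O–CH2 bond. In the right half the side-chain C=C is cut (cross metathesis) and the ring CH2OH goes back to a vinyl triflate.
- Both six-membered carbocycles then converge on (R)-cryptone 8. In each ring the carbon that carries the oxygenated one-carbon branch (C(CH2OH)= on the right, C(OH)(CH2O) on the left) lies between a ring CH2 and a ring CH, so it is a latent ketone flanked by its two α-carbons. The isopropyl-bearing carbon lies between the other ring CH2 and the CH that carries the side chain, so it is a latent 2-isopropylacrolein.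
- Cutting the CH2–CH2 bond and the CH–CH(side chain) bond therefore divides the ring into a 1,3-dinucleophile (tert-butyl 3-oxobutanoate, ester as removable activating group) and a 1,3-dielectrophile (enal 3).
- Forward: α-methylenation of 3-methylbutanal, then one-pot Michael addition/protonation/aldol condensation/decarboxylation to 8. One vinyl conjugate addition with silyl trapping gives enol ether 10, which is used twice (triflation → acid 19; hydroxymethylation → epoxide 22). The halves are joined, then the acid carbon is oxidised, the acrylate tether attached, the seven-membered lactone closed and all protecting groups removed.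
- Stereochemistry: C4 of 8 comes from catalyst-controlled protonation, the only enantio-determining event. It is relayed by anti vinyl addition, anti (and thermodynamic) hydroxymethylation, and axial methylene transfer. Alkene geometries come from reversible cross metathesis (E) and from the ring.

Key step: step 2

Remark: in step 2 the catalyst enantiomer that protonates the enamine to the 4R aldehyde is used; the (S)-tert-leucine-derived diamine is written, and its antipode serves equally if the sense of induction is the opposite.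

Step 1
Reactants: 1 3-methylbutanal; 2 formaldehyde (37% aqueous)
Product: 3 3-methyl-2-methylidenebutanal (2-isopropylacrolein)
Conditions: pyrrolidine (10 mol%), propanoic acid (10 mol%), iPrOH, 45 °C
Reagents that add atoms: none
Why: Amine/acid-catalysed Mannich condensation–elimination (organocatalytic α-methylenation of aldehydes) is reliable for α-unbranched aldehydes; no stereocentre is formed.

Step 2
Reactants: 3 3-methyl-2-methylidenebutanal; 4 tert-butyl 3-oxobutanoate
Product: 8 (4R)-4-(propan-2-yl)cyclohex-2-en-1-one ((R)-cryptone), via Michael adduct 5 (not isolated), via enone ester 6 (not isolated), via keto acid 7 (not isolated)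
Conditions: (S)-N1,N1-diethyl-3,3-dimethylbutane-1,2-diamine·CF3SO3H (20 mol%), toluene, 0 °C → rt; then TsOH·H2O (30 mol%), toluene, 70 °C
Reagents that add atoms: none
Why: Proposed new method: the primary amine of the catalyst should condense with enal 3 to an iminium ion, the enol of 4 adds to its CH2 terminus (the C5–C6 bond of 8), and the enamine so formed is protonated on one face by the ammonium arm held on the same nitrogen before hydrolysis to 5; TsOH then effects the aldol condensation of the methyl ketone onto the aldehyde (the C2=C3 bond of 8), loss of 2-methylpropene from 6 and decarboxylation of 7. The closest known reaction types are the primary-amine-catalysed conjugate addition with enantioselective protonation of 2-substituted acroleins (shown for indole and thiol nucleophiles) and the one-pot amine-catalysed Michael addition of tert-butyl 3-oxobutanoate to enals followed by acid-promoted aldol condensation and decarboxylation to cyclohexenones; their union on a 2-alkylacrolein with a β-keto ester nucleophile is without precedent. The ring closes by a 6-(enolendo)-exo-trig aldol addition and dehydration. The single new stereocentre, C4, is set by the catalyst in the protonation, and because the α-branched aldehyde re-enters the same enamine both of its epimers are funnelled to the 4R form until cyclisation, after which the centre lies γ to the enone carbonyl. The step needs 1,4- instead of 1,2-addition and C- instead of O-alkylation (soft, doubly stabilised enol on an iminium ion), six- instead of four-membered aldol closure (only the methyl carbon of 5 can reach the aldehyde without strain) and enantiofacial protonation (delivery from the ammonium group next to the enamine nitrogen).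

Step 3
Reactants: 8 (R)-cryptone
Product: 10 trimethyl{[(3R,4R)-4-(propan-2-yl)-3-vinylcyclohex-1-en-1-yl]oxy}silane, via bromomagnesium enolate 9 (not isolated)
Conditions: CH2=CHMgBr (1.2 equiv), CuBr·SMe2 (10 mol%), THF, −78 °C; then Me3SiCl, Et3N, DMPU, −78 °C → rt; pentane, cold aq NaHCO3
Reagents that add atoms: vinylmagnesium bromide, C=C[Mg]Br; chlorotrimethylsilane, C[Si](C)(C)Cl
Why: CuBr·SMe2-catalysed 1,4-addition of a vinyl Grignard reagent to a 4-substituted cyclohexenone takes place anti to the C4 isopropyl group (new C3 centre R, trans), and O-silylation of the regiodefined enolate gives an isolable silyl enol ether that fixes the double bond between C1 and C2 and serves both halves.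

Step 4
Reactants: 10 silyl enol ether
Product: 12 (3R,4R)-4-(propan-2-yl)-3-vinylcyclohex-1-en-1-yl trifluoromethanesulfonate, via lithium enolate 11 (not isolated)
Conditions: MeLi (1.05 equiv), THF, 0 °C; then PhNTf2, −78 °C → rt; H2O work-up
Reagents that add atoms: N-phenylbis(trifluoromethanesulfonimide), O=S(=O)(N(c1ccccc1)S(=O)(=O)C(F)(F)F)C(F)(F)F; methyllithium, [Li]C (supplies only the lithium of intermediate 11)
Why: Regiospecific regeneration of the lithium enolate from the trimethylsilyl enol ether with methyllithium, followed by O-triflation with PhNTf2, keeps the double bond between C1 and C2; no stereocentre is touched.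

Step 5
Reactants: 12 vinyl triflate
Product: 13 [(3R,4R)-4-(propan-2-yl)-3-vinylcyclohex-1-en-1-yl]methanol
Conditions: Bu3SnCH2OH, Pd(PPh3)4 (5 mol%), LiCl, 1,4-dioxane, 100 °C
Reagents that add atoms: (tributylstannyl)methanol, CCCC[Sn](CCCC)(CCCC)CO
Why: Stille coupling of a vinyl triflate with the hydroxymethylstannane (LiCl-assisted) should install the ring CH2OH without moving the double bond; no stereocentre is touched.

Step 6
Reactants: 13 allylic alcohol
Product: 14 1-methoxy-4-({[(3R,4R)-4-(propan-2-yl)-3-vinylcyclohex-1-en-1-yl]methoxy}methyl)benzene (PMB ether of 13)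
Conditions: NaH, 4-MeOC6H4CH2Cl, Bu4NI (cat.), DMF, 0 °C → rt
Reagents that add atoms: 4-methoxybenzyl chloride, COc1ccc(CCl)cc1
Why: Williamson etherification of the primary allylic alcohol; the PMB group survives fluoride, base and olefin metathesis and falls in the final acid step.

Step 7
Reactants: 15 methyl 2-(bromomethyl)prop-2-enoate; 16 4-methoxybenzyl alcohol
Product: 17 methyl 2-{[(4-methoxybenzyl)oxy]methyl}prop-2-enoate
Conditions: Et3N, CH2Cl2, 0 °C → rt
Reagents that add atoms: none
Why: Tertiary-amine-mediated substitution of a 2-(bromomethyl)acrylate by an alcohol (SN2'–SN2' through the allylammonium salt) is a standard route to 2-(alkoxymethyl)acrylates.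

Step 8
Reactants: 14 PMB ether; 17 methyl 2-{[(4-methoxybenzyl)oxy]methyl}prop-2-enoate
Product: 18 methyl (2E)-2-{[(4-methoxybenzyl)oxy]methyl}-3-[(1R,6R)-3-{[(4-methoxybenzyl)oxy]methyl}-6-(propan-2-yl)cyclohex-2-en-1-yl]prop-2-enoate
Conditions: 17 (3 equiv), second-generation Hoveyda–Grubbs catalyst RuCl2(H2IMes)(=CH-C6H4-2-OiPr) (10 mol%), CH2Cl2, 40 °C
Reagents that add atoms: none
Why: Olefin cross metathesis between the only monosubstituted alkene of 14 and the 1,1-disubstituted acrylate should give the trisubstituted enoate, the trisubstituted ring alkene being inert and the E isomer (ester trans to the branched ring carbon) being the thermodynamically preferred product of reversible metathesis.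

Step 9
Reactants: 18 methyl ester
Product: 19 (2E)-2-{[(4-methoxybenzyl)oxy]methyl}-3-[(1R,6R)-3-{[(4-methoxybenzyl)oxy]methyl}-6-(propan-2-yl)cyclohex-2-en-1-yl]prop-2-enoic acid
Conditions: LiOH, THF/MeOH/H2O, 40 °C; then 1 M HCl to pH 3
Reagents that add atoms: lithium hydroxide, [Li+].[OH-]
Why: Saponification of the methyl ester; PMB ethers, both trisubstituted alkenes and the two stereocentres are inert to aqueous LiOH.

Step 10
Reactants: 10 silyl enol ether; 2 formaldehyde (37% aqueous)
Product: 20 (2R,3R,4R)-2-(hydroxymethyl)-4-(propan-2-yl)-3-vinylcyclohexan-1-one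
Conditions: 37% aq HCHO (5 equiv), Yb(OTf)3 (10 mol%), THF, rt
Reagents that add atoms: none
Why: Yb(OTf)3-catalysed aqueous Mukaiyama aldol reaction (hydroxymethylation) of the silyl enol ether with formaldehyde forms the new bond at C2 only and on carbon only, anti to the adjacent vinyl group; the C2 centre is epimerisable and the all-equatorial trans,trans ketone is also the thermodynamic isomer.

Step 11
Reactants: 20 hydroxy ketone
Product: 21 (2R,3R,4R)-4-(propan-2-yl)-2-({[tri(propan-2-yl)silyl]oxy}methyl)-3-vinylcyclohexan-1-one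
Conditions: iPr3SiCl, imidazole, DMF, 0 °C → rt
Reagents that add atoms: chlorotri(propan-2-yl)silane, CC(C)[Si](Cl)(C(C)C)C(C)C
Why: Silylation of the primary alcohol under mild imidazole buffering avoids dehydration of the β-hydroxy ketone, and the bulky silyl ether survives the ylide and carbonate steps before its removal with fluoride in step 14; no stereocentre is touched.

Step 12
Reactants: 21 ketone
Product: 22 (3S,4R,5R,6R)-6-(propan-2-yl)-4-({[tri(propan-2-yl)silyl]oxy}methyl)-5-vinyl-1-oxaspiro[2.5]octane
Conditions: Me3S+ I−, KN(SiMe3)2, THF, −10 → 0 °C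
Reagents that add atoms: trimethylsulfonium iodide, C[S+](C)C.[I-]
Why: Corey–Chaykovsky epoxidation: dimethylsulfonium methylide adds irreversibly along the axial trajectory of the chair with three equatorial substituents, so the new CH2 becomes axial (cis to the CH2OSi group) and the oxygen equatorial, which sets the spiro centre as S.

Step 13
Reactants: 19 acid; 22 spiro-epoxide
Product: 23 [(1S,2R,3R,4R)-1-hydroxy-4-(propan-2-yl)-2-({[tri(propan-2-yl)silyl]oxy}methyl)-3-vinylcyclohexyl]methyl ester of acid 19
Conditions: 19 (1.2 equiv), Cs2CO3 (0.2 equiv), DMF, 80 °C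
Reagents that add atoms: none
Why: Carboxylate opening of a 2,2-disubstituted epoxide occurs by SN2 attack at the CH2 terminus, which joins the two halves as the primary ester and releases the tertiary alcohol with its configuration untouched; catalytic base keeps the alkoxide protonated by the excess acid.

Step 14
Reactants: 23 silyl ether
Product: 24 [(1S,2R,3R,4R)-1-hydroxy-2-(hydroxymethyl)-4-(propan-2-yl)-3-vinylcyclohexyl]methyl ester of acid 19
Conditions: HF·pyridine, pyridine, THF, 0 °C → rt
Reagents that add atoms: none
Why: Fluoride cleavage of the primary silyl ether; PMB ethers, esters and the tertiary alcohol are stable to buffered HF·pyridine.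

Step 15
Reactants: 24 diol
Product: 26 (1S,2S,5R,6R)-2-hydroxy-2-(acyloxymethyl)-5-(propan-2-yl)-6-vinylcyclohexane-1-carboxylic acid (acyl = acyl group of 19), via hydroxy aldehyde 25 (not isolated)
Conditions: TEMPO (20 mol%), PhI(OAc)2 (2.5 equiv), MeCN/H2O (pH 7 buffer), rt
Reagents that add atoms: water, O
Why: Oxoammonium (TEMPO/PhI(OAc)2) oxidation of the primary alcohol through the aldehyde hydrate gives the acid under near-neutral conditions, leaving the tertiary alcohol, PMB ethers and alkenes intact; the α-centre stays in its equatorial (thermodynamic) configuration.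

Step 16
Reactants: 26 hydroxy acid; 27 tert-butyl 2-(bromomethyl)prop-2-enoate
Product: 28 2-(tert-butoxycarbonyl)prop-2-en-1-yl ester of acid 26
Conditions: Cs2CO3 (0.6 equiv), DMF, 0 °C → rt
Reagents that add atoms: none
Why: O-Alkylation of the caesium salt of 26 by the allylic bromide (SN2 and SN2' lead to the same ester) installs the 2-(alkoxycarbonyl)allyl ester that carries the missing three carbons of the oxepinone.

Step 17
Reactants: 28 triene ester
Product: 29 bis-PMB ether tert-butyl ester of the target (trans-fused seven-membered lactone closed)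
Conditions: second-generation Hoveyda–Grubbs catalyst RuCl2(H2IMes)(=CH-C6H4-2-OiPr) (10 mol%), toluene (2 mM), 80 °C
Reagents that add atoms: none
Why: Ring-closing metathesis between the vinyl group and the acrylate methylene, held 1,2-trans-diequatorial on the cyclohexane, should close the seven-membered lactone; the trisubstituted alkenes of the other half do not take part and the alkene geometry is dictated by the ring.

Step 18
Reactants: 29 protected target
Product: 30 CNP0361406.2
Conditions: CF3CO2H/CH2Cl2 (1:4), anisole, 0 °C → rt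
Reagents that add atoms: none
Why: Acidolysis removes the tert-butyl ester (as 2-methylpropene) and both PMB ethers (benzylic cations trapped by anisole) in one operation; the lactone, the linking ester and the tertiary alcohol are expected to survive cold trifluoroacetic acid.

**Compound list**

1 | 3-methylbutanal | CC(C)CC=O | starting material
2 | formaldehyde (37% aqueous) | C=O | starting material
3 | 3-methyl-2-methylidenebutanal | CC(C)C(=C)C=O | intermediate
4 | tert-butyl 3-oxobutanoate | CC(=O)CC(=O)OC(C)(C)C | starting material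
5 | tert-butyl (4R)-2-acetyl-4-formyl-5-methylhexanoate (both C2 epimers) | CC(C)[C@H](C=O)CC(C(C)=O)C(=O)OC(C)(C)C | intermediate
6 | tert-butyl (5R)-2-oxo-5-(propan-2-yl)cyclohex-3-ene-1-carboxylate | CC(C)[C@H]1CC(C(=O)OC(C)(C)C)C(=O)C=C1 | intermediate
7 | (5R)-2-oxo-5-(propan-2-yl)cyclohex-3-ene-1-carboxylic acid | CC(C)[C@H]1CC(C(=O)O)C(=O)C=C1 | intermediate
8 | (4R)-4-(propan-2-yl)cyclohex-2-en-1-one ((R)-cryptone) | CC(C)[C@H]1CCC(=O)C=C1 | intermediate
9 | bromomagnesium (3R,4R)-4-(propan-2-yl)-3-vinylcyclohex-1-en-1-olate | C=C[C@H]1C=C(O[Mg]Br)CC[C@@H]1C(C)C | intermediate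
10 | trimethyl{[(3R,4R)-4-(propan-2-yl)-3-vinylcyclohex-1-en-1-yl]oxy}silane | C=C[C@H]1C=C(O[Si](C)(C)C)CC[C@@H]1C(C)C | intermediate
11 | lithium (3R,4R)-4-(propan-2-yl)-3-vinylcyclohex-1-en-1-olate | C=C[C@H]1C=C(O[Li])CC[C@@H]1C(C)C | intermediate
12 | (3R,4R)-4-(propan-2-yl)-3-vinylcyclohex-1-en-1-yl trifluoromethanesulfonate | C=C[C@H]1C=C(OS(=O)(=O)C(F)(F)F)CC[C@@H]1C(C)C | intermediate
13 | [(3R,4R)-4-(propan-2-yl)-3-vinylcyclohex-1-en-1-yl]methanol | C=C[C@H]1C=C(CO)CC[C@@H]1C(C)C | intermediate
14 | PMB ether of 13 | C=C[C@H]1C=C(COCc2ccc(OC)cc2)CC[C@@H]1C(C)C | intermediate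
15 | methyl 2-(bromomethyl)prop-2-enoate | C=C(CBr)C(=O)OC | starting material
16 | 4-methoxybenzyl alcohol | COc1ccc(CO)cc1 | starting material
17 | methyl 2-{[(4-methoxybenzyl)oxy]methyl}prop-2-enoate | C=C(COCc1ccc(OC)cc1)C(=O)OC | intermediate
18 | methyl (2E)-2-{[(4-methoxybenzyl)oxy]methyl}-3-[(1R,6R)-3-{[(4-methoxybenzyl)oxy]methyl}-6-(propan-2-yl)cyclohex-2-en-1-yl]prop-2-enoate | COC(=O)/C(=C/[C@H]1C=C(COCc2ccc(OC)cc2)CC[C@@H]1C(C)C)COCc1ccc(OC)cc1 | intermediate
19 | (2E)-2-{[(4-methoxybenzyl)oxy]methyl}-3-[(1R,6R)-3-{[(4-methoxybenzyl)oxy]methyl}-6-(propan-2-yl)cyclohex-2-en-1-yl]prop-2-enoic acid | OC(=O)/C(=C/[C@H]1C=C(COCc2ccc(OC)cc2)CC[C@@H]1C(C)C)COCc1ccc(OC)cc1 | intermediate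
20 | (2R,3R,4R)-2-(hydroxymethyl)-4-(propan-2-yl)-3-vinylcyclohexan-1-one | CC(C)[C@H]1CCC(=O)[C@@H](CO)[C@@H]1C=C | intermediate
21 | (2R,3R,4R)-4-(propan-2-yl)-2-({[tri(propan-2-yl)silyl]oxy}methyl)-3-vinylcyclohexan-1-one | CC(C)[C@H]1CCC(=O)[C@@H](CO[Si](C(C)C)(C(C)C)C(C)C)[C@@H]1C=C | intermediate
22 | (3S,4R,5R,6R)-6-(propan-2-yl)-4-({[tri(propan-2-yl)silyl]oxy}methyl)-5-vinyl-1-oxaspiro[2.5]octane | CC(C)[C@H]1CC[C@@]2(CO2)[C@@H](CO[Si](C(C)C)(C(C)C)C(C)C)[C@@H]1C=C | intermediate
23 | [(1S,2R,3R,4R)-1-hydroxy-4-(propan-2-yl)-2-({[tri(propan-2-yl)silyl]oxy}methyl)-3-vinylcyclohexyl]methyl ester of 19 | CC(C)[C@H]1CC[C@@](O)(COC(=O)/C(=C/[C@H]2C=C(COCc3ccc(OC)cc3)CC[C@@H]2C(C)C)COCc2ccc(OC)cc2)[C@@H](CO[Si](C(C)C)(C(C)C)C(C)C)[C@@H]1C=C | intermediate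
24 | [(1S,2R,3R,4R)-1-hydroxy-2-(hydroxymethyl)-4-(propan-2-yl)-3-vinylcyclohexyl]methyl ester of 19 | CC(C)[C@H]1CC[C@@](O)(COC(=O)/C(=C/[C@H]2C=C(COCc3ccc(OC)cc3)CC[C@@H]2C(C)C)COCc2ccc(OC)cc2)[C@@H](CO)[C@@H]1C=C | intermediate
25 | [(1S,2S,3R,4R)-2-formyl-1-hydroxy-4-(propan-2-yl)-3-vinylcyclohexyl]methyl ester of 19 | CC(C)[C@H]1CC[C@@](O)(COC(=O)/C(=C/[C@H]2C=C(COCc3ccc(OC)cc3)CC[C@@H]2C(C)C)COCc2ccc(OC)cc2)[C@@H](C=O)[C@@H]1C=C | intermediate
26 | (1S,2S,5R,6R)-2-hydroxy-2-(acyloxymethyl)-5-(propan-2-yl)-6-vinylcyclohexane-1-carboxylic acid, acyl from 19 | CC(C)[C@H]1CC[C@@](O)(COC(=O)/C(=C/[C@H]2C=C(COCc3ccc(OC)cc3)CC[C@@H]2C(C)C)COCc2ccc(OC)cc2)[C@@H](C(=O)O)[C@@H]1C=C | intermediate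
27 | tert-butyl 2-(bromomethyl)prop-2-enoate | C=C(CBr)C(=O)OC(C)(C)C | starting material
28 | 2-(tert-butoxycarbonyl)prop-2-en-1-yl ester of 26 | CC(C)[C@H]1CC[C@@](O)(COC(=O)/C(=C/[C@H]2C=C(COCc3ccc(OC)cc3)CC[C@@H]2C(C)C)COCc2ccc(OC)cc2)[C@@H](C(=O)OCC(=C)C(=O)OC(C)(C)C)[C@@H]1C=C | intermediate
29 | bis-PMB ether tert-butyl ester of the target | CC(C)[C@H]1CC[C@@](O)(COC(=O)/C(=C/[C@H]2C=C(COCc3ccc(OC)cc3)CC[C@@H]2C(C)C)COCc2ccc(OC)cc2)[C@H]2C(=O)OCC(C(=O)OC(C)(C)C)=C[C@H]12 | intermediate
30 | CNP0361406.2 | CC(C)[C@H]1CC[C@@](O)(COC(=O)/C(=C/[C@H]2C=C(CO)CC[C@@H]2C(C)C)CO)[C@H]2C(=O)OCC(C(=O)O)=C[C@H]12 | target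

**Step count and risks**

Total steps: 18. Longest linear sequence: 14 (steps 1, 2, 3, 4, 5, 6, 8, 9, 13, 14, 15, 16, 17, 18).

Steps most likely to fail:

1. Step 2. Enantiofacial control in the protonation may be insufficient, and the configuration of the α-branched aldehyde (or of the γ-centre of the enone) may erode during the acid-promoted ring closure. Fallback: setting out from 1, the known enamine-catalysed Michael addition of 1 to but-3-en-2-one (the enantiomer of α,α-diphenylprolinol methyl ether that gives the 2R aldehyde, catechol-type co-catalyst) should give (2R)-5-oxo-2-(propan-2-yl)hexanal F1. Its base-mediated aldol condensation (LiOH, iPrOH) closes the ring through the C4–C5 and C2–C3 bonds instead and comes back to the route at 8.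

2. Step 8. Cross metathesis of the hindered, allylically branched vinyl group with a 1,1-disubstituted acrylate may be sluggish, and double-bond migration into conjugation with the ring alkene may compete. Fallback: setting out from 13, the metathesis is made intramolecular through a temporary silicon tether. Silylation of 13 with iPr2SiCl2/imidazole followed by methyl 2-(hydroxymethyl)prop-2-enoate should give the mixed bis-alkoxysilane methyl 2-({[di(propan-2-yl)({[(3R,4R)-4-(propan-2-yl)-3-vinylcyclohex-1-en-1-yl]methoxy})silyl]oxy}methyl)prop-2-enoate F2. Ring-closing metathesis (RuCl2(H2IMes)(=CH-C6H4-2-OiPr), dilute toluene) gives the ten-membered silylene-bridged enoate F3, in which the ring enforces the required geometry. HF·pyridine releases methyl (2E)-2-(hydroxymethyl)-3-[(1R,6R)-3-(hydroxymethyl)-6-(propan-2-yl)cyclohex-2-en-1-yl]prop-2-enoate F4. Double protection with 4-methoxybenzyl 2,2,2-trichloroacetimidate and La(OTf)3 (cat.) comes back to the route at 18.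

3. Step 13. SN2 opening at the axial, neopentyl-type CH2 of the epoxide by a weakly nucleophilic conjugated carboxylate may be slow, with acyl transfer or decomposition competing at the temperature needed. Fallback: setting out from 22, the epoxide is opened with the smaller, stronger nucleophile hydroxide (KOH, 1,4-dioxane/H2O, 90 °C) to (1S,2R,3R,4R)-1-(hydroxymethyl)-4-(propan-2-yl)-2-({[tri(propan-2-yl)silyl]oxy}methyl)-3-vinylcyclohexan-1-ol F5. The union is then made by acylation instead of alkylation: Yamaguchi esterification of the primary hydroxyl with 19 (2,4,6-trichlorobenzoyl chloride, Et3N, then DMAP) comes back to the route at 23.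

**Further compounds**

F1 | step 2 | (2R)-5-oxo-2-(propan-2-yl)hexanal | CC(C)[C@H](C=O)CCC(C)=O
F2 | step 8 | methyl 2-({[di(propan-2-yl)({[(3R,4R)-4-(propan-2-yl)-3-vinylcyclohex-1-en-1-yl]methoxy})silyl]oxy}methyl)prop-2-enoate | C=C[C@H]1C=C(CO[Si](C(C)C)(C(C)C)OCC(=C)C(=O)OC)CC[C@@H]1C(C)C
F3 | step 8 | ten-membered di(propan-2-yl)silylene-bridged ring-closing metathesis product (ester trans to the ring carbon) | COC(=O)/C1=C/[C@H]2C=C(CO[Si](C(C)C)(C(C)C)OC1)CC[C@@H]2C(C)C
F4 | step 8 | methyl (2E)-2-(hydroxymethyl)-3-[(1R,6R)-3-(hydroxymethyl)-6-(propan-2-yl)cyclohex-2-en-1-yl]prop-2-enoate | COC(=O)/C(=C/[C@H]1C=C(CO)CC[C@@H]1C(C)C)CO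
F5 | step 13 | (1S,2R,3R,4R)-1-(hydroxymethyl)-4-(propan-2-yl)-2-({[tri(propan-2-yl)silyl]oxy}methyl)-3-vinylcyclohexan-1-ol | CC(C)[C@H]1CC[C@@](O)(CO)[C@@H](CO[Si](C(C)C)(C(C)C)C(C)C)[C@@H]1C=C
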